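## Analysis of the target

Betaethrin E (22) has no fused rings and no stereocentre: it is two benzene rings joined by one ether oxygen, so the synthesis is a problem of substitution pattern and of keeping three oxygens distinct. Taking the benzylic carbon of ring A as A1, ring A carries CH2O‑palmitoyl at A1, the ether oxygen at A2, a free hydroxyl at A3 and a methoxy group at A5, with A4 and A6 unsubstituted. Ring B is a methyl benzoate (B1) with the ether oxygen at B2, a methyl group at B4 and a hydroxyl at B6 that is hydrogen-bonded to the ester. The ether oxygen has two ortho substituents on ring A (A1, A3) and the ester next to it on ring B, so coupling two finished arenes would be a hindered, electronically unfavourable C–O bond formation. The sensitive groups are the primary benzylic palmitate (base, strong nucleophiles, hydrogenolysis), the methyl ester and the two phenols, which must stay distinguishable from the A5 methyl ether. The hard part is therefore to make the hindered ether and to arrive at A2‑O‑aryl, A3‑OH and A5‑OMe already differentiated, with the palmitate intact. The strategy rests on the fact that A3‑OH is ortho to the ether carbon A2 and meta to A5‑OMe. This is the pattern produced when a vinylketene (A3, A2, A1, A6) is combined with an alkoxyalkyne (A4, A5), the ketene carbonyl becoming the A3 hydroxyl.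

## Retrosynthetic reasoning

**22 to 21.** The last operation is only the O–CH3 bond at B6. The B6 hydroxyl has to be masked while the acid is activated, the diazo group is introduced and a ketene is generated, because a free phenol would be acylated, alkylated or would capture the ketene. In methyl ether 21 this is the only aryl ether ortho to a carbonyl group, so a chelating Lewis acid can remove it without an orthogonal partner. The forward step must tell B6‑OMe from A5‑OMe and spare the palmitate.

**21 to 13 and 16.** Ring A is opened at A3–A4, A5–A6 and A2–A3. Cutting the aryl–oxygen bond between two complete rings instead would leave the hindered coupling described above. Cutting ring A moves that C–O bond back to an acyclic stage, delivers A3‑OH free and already different from A5‑OMe, and lets the palmitate ride in on the precursor. The forward reaction has to turn diazoketone 13 into vinylketene 17, combine it with methoxyethyne 16 in the correct orientation, and carry the adduct through ring opening and ring closure to phenol 21.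

**13 to 11.** The bond between the acyl carbon and the diazomethyl carbon is cut, leading through acid chloride 12 back to acid 11. Acid 11 already holds A1, A2, the future A3 carbon and both side groups. The added carbon becomes A6 after the Wolff shift. The forward step must activate the acid without harming the enol ether or the allylic ester, and the diazo reagent must attack the acyl carbon and not the conjugated double bond.

**11 to 10 to 8 and 9.** Two ester bonds are cut: the tert-butyl ester of 10, so that the acid can be released by acid and not by base, which would remove the palmitate, and the palmitate acyl–oxygen bond, back to alcohol 8 and palmitoyl chloride 9. The palmitate is attached at this point and not earlier for a mechanistic reason. A 2‑(acyloxymethyl)acrylate is an allylic electrophile, and a phenoxide that adds to its β‑carbon can expel the carboxylate (SN2') in competition with the halide. Carrying the hydroxymethyl group as silyl ether 7 through the substitution costs two simple steps and removes that ambiguity. After the exchange no step uses a nucleophile that threatens the ester.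

**7 to 2 and 6.** The enol ether C–O bond, the future A2–O bond, is cut. The hindered ether oxygen is joined to an unhindered sp2 CH carbon by addition–elimination of phenol 2 on bromoacrylate 6, activated by the ester. The forward step should give the E enol ether, with the aryloxy group anti to the ester.

**6 to 4 to 3, 2 to 1, 16 to 14.** What remains are functional-group operations on commercial materials. Bromoacrylate 6 comes from silyl ether 4 by bromination and dehydrobromination, and 4 from hydroxymethylacrylate 3. Phenol 2 is the monomethyl ether of the symmetrical diol 1. Alkyne 16 comes from chloroacetal 14 by double elimination.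

## Alternatives that were turned down

Alternative 1: Ring B is disconnected at B1–B2 and B3–B4 into the ring A aryl ethynyl ether A2 and the pyrone A3. In the forward direction A2 and A3 undergo an inverse-demand [4+2] cycloaddition and the bridged lactone aromatizes by decarboxylation to the bis-acetal diaryl ether A1.
- For it: the route is convergent and the orientation is well founded, since the nucleophilic CH terminus of A2 should join the electrophilic C6 of A3.
- Against it: A2 has to be made from the fully substituted ring A phenol A4 by strong-base ynol ether chemistry, which a palmitate cannot survive. Both ring A oxygens must therefore travel as acetals, and the palmitate has to be put on at the end selectively beside free phenols. The 4‑methoxy group makes A3 a less electron-poor diene, so the thermally fragile A2 would need forcing conditions. A4 itself needs a regiocontrolled synthesis.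
- Comparison: A1 still carries the B6 methyl ether, so it needs the same demethylation as step 11 in addition to two acetal cleavages and a selective acylation. The chosen route is more linear, but it reaches 21 with the palmitate in place and A3‑OH free, one step from 22.

Alternative 2: Ring A is taken back to the cyclohexane‑1,3‑dione A5, disconnected at A2–A1 and A4–A5 into the aryloxyacetone A6 and the silyloxycrotonate A7. In the forward direction the aryloxy-bearing carbon of A6 adds to A7 in a Michael reaction and the methyl ketone then closes onto the ester in a Claisen-type condensation.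
- For it: it uses only enolate chemistry, with no light, no diazo compound and no volatile alkyne. On ease of operation and scale it is stronger than the chosen route.
- Against it: A5 is one oxidation level below the arene. After dehydrogenation the two ring A oxygens have to be told apart in a methylation, and the silyl ether must then be exchanged for the palmitate beside three phenolic hydroxyls. Regiochemistry of enolization of A6 is a further risk.
- Comparison: about four steps with open selectivity questions follow its key step. In the chosen route the benzannulation fixes A3‑OH against A5‑OMe by mechanism, and one step follows it.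

Alternative 3: Ring B is disconnected at B2–B3 and B6–B1 into the aryloxypropiolate A9 and the silyl ketene acetal diene A10. In the forward direction a [4+2] cycloaddition and loss of the alkoxy group give A8 with the B6 hydroxyl free.
- For it: no late demethylation is needed, and on that point it is stronger than the chosen route. The orientation of 1,1‑dioxygenated dienes is reliable and the route is convergent.
- Against it: A9 is a push–pull alkyne whose donor oxygen lowers its dienophilicity and which hydrates easily. It again comes from phenol A4 through acetylide chemistry, so the acetal groups and the selective late palmitoylation return.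
- Comparison: it trades the single chelation-controlled demethylation of the chosen route for two deprotections and one selective acylation, and it needs A4. The chosen route builds both rings' substitution from 1, 3, 9 and 14.

Key step: step 10

## Route

Remark on the chemistry: the double-bond geometry of 6–13 disappears when ring A becomes aromatic. E is specified because it is the expected isomer and the better one for ring closure, not because the target requires it.

Step 1
Reactants: 1 methyl 2,6-dihydroxy-4-methylbenzoate
Product: 2 methyl 2-hydroxy-6-methoxy-4-methylbenzoate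
Conditions: MeI (1.05 equiv), K2CO3 (1.1 equiv), acetone, 20 → 40 °C
Reagents that add atoms: iodomethane, CI
Why: Williamson O-methylation of one of two equivalent hydroxyls, so there is no regiochemical question; the hydroxyl that remains is hydrogen-bonded to the ester and much less nucleophilic, so one equivalent of MeI should stop at the monoether.

Step 2
Reactants: 3 tert-butyl 2-(hydroxymethyl)acrylate
Product: 4 tert-butyl 2-{[(tert-butyldimethylsilyl)oxy]methyl}acrylate
Conditions: TBSCl, imidazole, CH2Cl2, 0 → 20 °C
Reagents that add atoms: tert-butyldimethylsilyl chloride, CC(C)(C)[Si](C)(C)Cl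
Why: Standard silylation of a primary allylic alcohol; a silyloxy group is not a leaving group, which closes the SN2' channel that an acyloxymethyl acrylate would offer to the phenoxide in step 4.

Step 3
Reactants: 4 tert-butyl 2-{[(tert-butyldimethylsilyl)oxy]methyl}acrylate
Product: 6 tert-butyl (E)-3-bromo-2-{[(tert-butyldimethylsilyl)oxy]methyl}acrylate, via dibromide 5 (not isolated)
Conditions: Br2 (1.05 equiv), CH2Cl2, 0 → 20 °C; then DBU (1.2 equiv), 0 → 20 °C
Reagents that add atoms: bromine, BrBr
Why: Bromine addition to the acrylate followed by anti E2 dehydrobromination, the route by which 3-bromomethacrylates are made; the tertiary α-bromide should leave with a proton of the CH2Br group, the more acidic of the two β-methylene groups, placing the vinylic bromine anti to the ester.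

Step 4
Reactants: 2 methyl 2-hydroxy-6-methoxy-4-methylbenzoate; 6 tert-butyl (E)-3-bromo-2-{[(tert-butyldimethylsilyl)oxy]methyl}acrylate
Product: 7 methyl 2-{[(E)-3-tert-butoxy-2-{[(tert-butyldimethylsilyl)oxy]methyl}-3-oxoprop-1-en-1-yl]oxy}-6-methoxy-4-methylbenzoate
Conditions: Cs2CO3 (1.5 equiv), DMF, 20 → 50 °C
Reagents that add atoms: none
Why: Vinylogous nucleophilic substitution by addition–elimination: the phenoxide of 2 adds to the β-carbon of 6 and the ester enolate expels bromide, so the hindered aryl–oxygen bond is made at an unhindered sp2 CH; retention in the substitution and the thermodynamic preference both point to the E enol ether.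

Step 5
Reactants: 7 methyl 2-{[(E)-3-tert-butoxy-2-{[(tert-butyldimethylsilyl)oxy]methyl}-3-oxoprop-1-en-1-yl]oxy}-6-methoxy-4-methylbenzoate
Product: 8 methyl 2-{[(E)-3-tert-butoxy-2-(hydroxymethyl)-3-oxoprop-1-en-1-yl]oxy}-6-methoxy-4-methylbenzoate
Conditions: HF·pyridine, pyridine, THF, 0 → 20 °C
Reagents that add atoms: none
Why: Fluoride-driven cleavage of a primary silyl ether under buffered, non-basic conditions; both esters and the vinylogous carbonate are inert to it.

Step 6
Reactants: 8 methyl 2-{[(E)-3-tert-butoxy-2-(hydroxymethyl)-3-oxoprop-1-en-1-yl]oxy}-6-methoxy-4-methylbenzoate; 9 palmitoyl chloride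
Product: 10 methyl 2-{[(E)-3-tert-butoxy-2-[(hexadecanoyloxy)methyl]-3-oxoprop-1-en-1-yl]oxy}-6-methoxy-4-methylbenzoate
Conditions: pyridine, DMAP (cat.), CH2Cl2, 0 → 20 °C
Reagents that add atoms: none
Why: Acylation of a primary allylic alcohol with an acid chloride; the palmitate enters only after the phenoxide chemistry is over, so the allylic ester is not exposed to SN2' displacement.

Step 7
Reactants: 10 methyl 2-{[(E)-3-tert-butoxy-2-[(hexadecanoyloxy)methyl]-3-oxoprop-1-en-1-yl]oxy}-6-methoxy-4-methylbenzoate
Product: 11 (E)-2-[(hexadecanoyloxy)methyl]-3-[3-methoxy-2-(methoxycarbonyl)-5-methylphenoxy]acrylic acid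
Conditions: CF3CO2H/CH2Cl2 (1:3), 0 → 20 °C
Reagents that add atoms: none
Why: Acidolysis of the tert-butyl ester by alkyl–oxygen cleavage, which leaves the primary palmitate, the methyl ester and the aryl methyl ether alone; the enol ether is a push–pull vinylogous carbonate with an ester on the adjacent carbon, so it should neither hydrolyse nor ionize under anhydrous acid.

Step 8
Reactants: 11 (E)-2-[(hexadecanoyloxy)methyl]-3-[3-methoxy-2-(methoxycarbonyl)-5-methylphenoxy]acrylic acid
Product: 13 methyl 2-{[(E)-4-diazo-2-[(hexadecanoyloxy)methyl]-3-oxobut-1-en-1-yl]oxy}-6-methoxy-4-methylbenzoate, via acid chloride 12 (not isolated)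
Conditions: (COCl)2 (1.5 equiv), DMF (cat.), CH2Cl2, 0 → 20 °C; evaporate; then CH2N2 (4 equiv), Et2O/THF, 0 °C
Reagents that add atoms: diazomethane, C=[N+]=[N-]; oxalyl chloride, O=C(Cl)C(=O)Cl (supplies only the chlorine of intermediate 12)
Why: Arndt–Eistert-type acylation of diazomethane by the acid chloride, with excess diazomethane taking up the HCl; the conjugated double bond is trisubstituted and carries a donor aryloxy group, so dipolar cycloaddition of diazomethane to it should be much slower than acylation.

Step 9
Reactants: 14 chloroacetaldehyde dimethyl acetal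
Product: 16 methoxyethyne, via sodium methoxyethynide 15 (not isolated)
Conditions: NaNH2 (3.2 equiv), liq. NH3, −33 °C; then sat. aq. NaCl, −70 → 0 °C, distil into ClCH2CH2Cl at −78 °C
Reagents that add atoms: none
Why: Base-induced double elimination (loss of methanol, then of HCl) gives the alkynyl ether, held as its sodium acetylide until the cold aqueous quench; this is the standard way to the lower alkoxyethynes from chloroacetals.

Step 10
Reactants: 13 methyl 2-{[(E)-4-diazo-2-[(hexadecanoyloxy)methyl]-3-oxobut-1-en-1-yl]oxy}-6-methoxy-4-methylbenzoate; 16 methoxyethyne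
Product: 21 methyl 2-{2-[(hexadecanoyloxy)methyl]-6-hydroxy-4-methoxyphenoxy}-6-methoxy-4-methylbenzoate, via vinylketene 17 (not isolated), via cyclobutenone 18 (not isolated), via dienylketene 19 (not isolated), via cyclohexadienone 20 (not isolated)
Conditions: hν (300 nm, Pyrex), 16 (5 equiv), ClCH2CH2Cl, 0 → 20 °C, sealed tube; vent excess 16; then 80 °C
Reagents that add atoms: none
Why: Irradiation expels the diazo nitrogen from 13 and the alkenyl group migrates (photochemical Wolff rearrangement) to give vinylketene 17, whose carbonyl carbon is the former acyl carbon. A [2+2] cycloaddition of the ketene C=C with methoxyethyne 16 then gives the 3-methoxy-4-vinylcyclobutenone 18 (bonds A3–A4 and A5–A6); polarization fixes the orientation, because the nucleophilic CH terminus of the ynol ether attacks the electrophilic ketene carbonyl carbon while the oxygen-bearing carbon joins the ketene terminus, which places OMe at A5, meta to the new hydroxyl. Four-electron conrotatory electrocyclic opening of 18, reversible and driven on by heat, gives dienylketene 19, and ring A is closed by a thermal six-electron disrotatory electrocyclization between the ketene carbon and the aryloxy-bearing enol ether carbon (bond A2–A3) to cyclohexadienone 20, which tautomerizes irreversibly to phenol 21. This is the diazoketone (photo-Wolff) form of the Danheiser benzannulation, established for alkenyl diazoketones with alkoxyalkynes; the unusual element here is only the aryloxy group at the vinylketene terminus. No stereocentre survives: the sp3 carbons of 18 and 20 are racemic and are erased by ring opening and tautomerization. The E geometry of 13 keeps the bulky aryloxy group on the outside of the closing triene, and its donor character should make that terminus more nucleophilic toward the ketene carbon. The selectivity needed is capture of 17 by the alkyne and not by the product phenol, the enol ether of another molecule or a second ketene, which the fivefold excess of the strongly nucleophilic ynol ether should secure; the palmitate and both esters are spectators.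

Step 11
Reactants: 21 methyl 2-{2-[(hexadecanoyloxy)methyl]-6-hydroxy-4-methoxyphenoxy}-6-methoxy-4-methylbenzoate
Product: 22 betaethrin E, methyl 2-{2-[(hexadecanoyloxy)methyl]-6-hydroxy-4-methoxyphenoxy}-6-hydroxy-4-methylbenzoate
Conditions: BCl3 (3 equiv), CH2Cl2, −78 → −10 °C; then aq. NaHCO3
Reagents that add atoms: none
Why: Chelation-directed Lewis acid demethylation: boron held by the ring B ester carbonyl reaches the ortho methoxy oxygen and chloride removes its methyl group. The A5 methoxy group has no neighbouring carbonyl, and the primary palmitate and the methyl ester are not cleaved at this temperature.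

## Compound list

1 | methyl 2,6-dihydroxy-4-methylbenzoate | COC(=O)c1c(O)cc(C)cc1O | starting material
2 | methyl 2-hydroxy-6-methoxy-4-methylbenzoate | COC(=O)c1c(O)cc(C)cc1OC | intermediate
3 | tert-butyl 2-(hydroxymethyl)acrylate | C=C(CO)C(=O)OC(C)(C)C | starting material
4 | tert-butyl 2-{[(tert-butyldimethylsilyl)oxy]methyl}acrylate | C=C(CO[Si](C)(C)C(C)(C)C)C(=O)OC(C)(C)C | intermediate
5 | tert-butyl 2,3-dibromo-2-{[(tert-butyldimethylsilyl)oxy]methyl}propanoate (racemic) | BrCC(Br)(CO[Si](C)(C)C(C)(C)C)C(=O)OC(C)(C)C | intermediate
6 | tert-butyl (E)-3-bromo-2-{[(tert-butyldimethylsilyl)oxy]methyl}acrylate (bromine anti to the ester) | CC(C)(C)OC(=O)/C(CO[Si](C)(C)C(C)(C)C)=C/Br | intermediate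
7 | methyl 2-{[(E)-3-tert-butoxy-2-{[(tert-butyldimethylsilyl)oxy]methyl}-3-oxoprop-1-en-1-yl]oxy}-6-methoxy-4-methylbenzoate | CC(C)(C)OC(=O)/C(CO[Si](C)(C)C(C)(C)C)=C/Oc1cc(C)cc(OC)c1C(=O)OC | intermediate
8 | methyl 2-{[(E)-3-tert-butoxy-2-(hydroxymethyl)-3-oxoprop-1-en-1-yl]oxy}-6-methoxy-4-methylbenzoate | CC(C)(C)OC(=O)/C(CO)=C/Oc1cc(C)cc(OC)c1C(=O)OC | intermediate
9 | palmitoyl chloride (hexadecanoyl chloride) | CCCCCCCCCCCCCCCC(Cl)=O | starting material
10 | methyl 2-{[(E)-3-tert-butoxy-2-[(hexadecanoyloxy)methyl]-3-oxoprop-1-en-1-yl]oxy}-6-methoxy-4-methylbenzoate | CC(C)(C)OC(=O)/C(COC(=O)CCCCCCCCCCCCCCC)=C/Oc1cc(C)cc(OC)c1C(=O)OC | intermediate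
11 | (E)-2-[(hexadecanoyloxy)methyl]-3-[3-methoxy-2-(methoxycarbonyl)-5-methylphenoxy]acrylic acid | OC(=O)/C(COC(=O)CCCCCCCCCCCCCCC)=C/Oc1cc(C)cc(OC)c1C(=O)OC | intermediate
12 | (E)-2-[(hexadecanoyloxy)methyl]-3-[3-methoxy-2-(methoxycarbonyl)-5-methylphenoxy]acryloyl chloride | ClC(=O)/C(COC(=O)CCCCCCCCCCCCCCC)=C/Oc1cc(C)cc(OC)c1C(=O)OC | intermediate
13 | methyl 2-{[(E)-4-diazo-2-[(hexadecanoyloxy)methyl]-3-oxobut-1-en-1-yl]oxy}-6-methoxy-4-methylbenzoate | O=C(C=[N+]=[N-])/C(COC(=O)CCCCCCCCCCCCCCC)=C/Oc1cc(C)cc(OC)c1C(=O)OC | intermediate
14 | chloroacetaldehyde dimethyl acetal (2-chloro-1,1-dimethoxyethane) | COC(CCl)OC | starting material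
15 | sodium methoxyethynide | COC#[C-].[Na+] | intermediate
16 | methoxyethyne | COC#C | intermediate
17 | methyl 2-{[(Z)-2-[(hexadecanoyloxy)methyl]-4-oxobuta-1,3-dien-1-yl]oxy}-6-methoxy-4-methylbenzoate (vinylketene; aryloxy anti to the ketene-bearing carbon) | O=C=C/C(COC(=O)CCCCCCCCCCCCCCC)=C/Oc1cc(C)cc(OC)c1C(=O)OC | intermediate
18 | methyl 2-{[(Z)-3-(hexadecanoyloxy)-2-(2-methoxy-4-oxocyclobut-2-en-1-yl)prop-1-en-1-yl]oxy}-6-methoxy-4-methylbenzoate (racemic) | O=C1C=C(OC)C1/C(COC(=O)CCCCCCCCCCCCCCC)=C/Oc2cc(C)cc(OC)c2C(=O)OC | intermediate
19 | methyl 2-{[(1Z,3E)-2-[(hexadecanoyloxy)methyl]-4-methoxy-6-oxohexa-1,3,5-trien-1-yl]oxy}-6-methoxy-4-methylbenzoate (dienylketene) | O=C=C/C(OC)=C\C(COC(=O)CCCCCCCCCCCCCCC)=C\Oc1cc(C)cc(OC)c1C(=O)OC | intermediate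
20 | methyl 2-({2-[(hexadecanoyloxy)methyl]-4-methoxy-6-oxocyclohexa-2,4-dien-1-yl}oxy)-6-methoxy-4-methylbenzoate (racemic) | O=C1C=C(OC)C=C(COC(=O)CCCCCCCCCCCCCCC)C1Oc2cc(C)cc(OC)c2C(=O)OC | intermediate
21 | methyl 2-{2-[(hexadecanoyloxy)methyl]-6-hydroxy-4-methoxyphenoxy}-6-methoxy-4-methylbenzoate | CCCCCCCCCCCCCCCC(=O)OCc1cc(OC)cc(O)c1Oc1cc(C)cc(OC)c1C(=O)OC | intermediate
22 | betaethrin E, methyl 2-{2-[(hexadecanoyloxy)methyl]-6-hydroxy-4-methoxyphenoxy}-6-hydroxy-4-methylbenzoate | CCCCCCCCCCCCCCCC(=O)OCc1cc(OC)cc(O)c1Oc1cc(C)cc(O)c1C(=O)OC | target

## Step count and least certain steps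

Total: 11 steps. Longest linear sequence: 9 steps (steps 2–8, 10 and 11, from 3).

**Step 10 (key step).** The most likely failure is capture of vinylketene 17 by something other than the alkyne: addition of the phenol of 21 already formed, [2+2] reaction with the enol ether of another molecule, or dimerization. This is favoured because 16 boils near room temperature, cannot be held at high concentration and tends to polymerize. Photochemical E/Z scrambling or degradation of the aryl enol ether chromophore is a second risk. The fallback changes the two-carbon partner to a non-volatile, storable ynol ether with a traceless silyl group. It sets out from sodium methoxyethynide 15 and diazoketone 13 and returns at 21. After evaporation of the ammonia, 15 is suspended in Et2O and silylated with Me3SiCl to (methoxyethynyl)trimethylsilane F1. F1 can be used in large excess and heated with 13 under the same irradiation. Through 17 the cascade should run by way of the silylated cyclobutenone F2, the silylated dienylketene F3 and the silylated cyclohexadienone F4 to the 4-silylphenol F5, the β-silicon helping the same orientation. Ipso protodesilylation of F5 (CF3CO2H, CH2Cl2, 0 °C) then gives 21.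

**Step 8.** Diazomethane may add as a dipole across the conjugated double bond to give a pyrazoline in place of acylation, the usual weakness of this reaction with unsaturated acid chlorides. The fallback avoids diazomethane by a detrifluoroacetylative diazo transfer. It sets out from acid chloride 12 and returns at 13. Coupling of 12 with MeZnCl under Pd(PPh3)4 catalysis (THF, 0 °C) gives the methyl ketone F6. Kinetic enolization with LiN(SiMe3)2 at −78 °C and trapping with CF3CO2CH2CF3 gives the trifluoroacetyl diketone F7. Diazo transfer from MsN3 (Et3N, H2O, MeCN) with loss of the trifluoroacetyl group then gives 13.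

**Step 3.** HBr may be lost toward the silyloxymethyl group, adventitious HBr may cleave the silyl ether, and control of the double-bond geometry may be poor. The fallback makes the vinyl bromide by olefination. It sets out from 4 and returns at 6. Ozonolysis of 4 (O3, CH2Cl2, −78 °C; Me2S) gives tert-butyl 3-[(tert-butyldimethylsilyl)oxy]-2-oxopropanoate F8. Wittig bromomethylenation with Ph3P=CHBr (from the phosphonium bromide and NaN(SiMe3)2, THF, −78 °C) gives 6 together with its Z isomer, tert-butyl (Z)-3-bromo-2-{[(tert-butyldimethylsilyl)oxy]methyl}acrylate F9, which is removed by chromatography.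

**Step 4.** Addition of the hindered, internally hydrogen-bonded phenoxide may be slow, and heating to compensate may erode the geometry or the silyl ether. The fallback replaces addition–elimination by an Ullmann-type C–O cross-coupling of 2 with 6 (CuI, N,N-dimethylglycine, Cs2CO3, dioxane, 90 °C), which should proceed with retention at the vinyl bromide. It sets out from 2 and 6, returns at 7 and makes no new compound.

## Further compounds

F1 | step 10 | (methoxyethynyl)trimethylsilane | COC#C[Si](C)(C)C
F2 | step 10 | methyl 2-{[(Z)-3-(hexadecanoyloxy)-2-[2-methoxy-4-oxo-3-(trimethylsilyl)cyclobut-2-en-1-yl]prop-1-en-1-yl]oxy}-6-methoxy-4-methylbenzoate (racemic) | O=C1C([Si](C)(C)C)=C(OC)C1/C(COC(=O)CCCCCCCCCCCCCCC)=C/Oc2cc(C)cc(OC)c2C(=O)OC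
F3 | step 10 | methyl 2-{[(1Z,3E)-2-[(hexadecanoyloxy)methyl]-4-methoxy-6-oxo-5-(trimethylsilyl)hexa-1,3,5-trien-1-yl]oxy}-6-methoxy-4-methylbenzoate | O=C=C([Si](C)(C)C)/C(OC)=C\C(COC(=O)CCCCCCCCCCCCCCC)=C\Oc1cc(C)cc(OC)c1C(=O)OC
F4 | step 10 | methyl 2-({2-[(hexadecanoyloxy)methyl]-4-methoxy-6-oxo-5-(trimethylsilyl)cyclohexa-2,4-dien-1-yl}oxy)-6-methoxy-4-methylbenzoate (racemic) | O=C1C([Si](C)(C)C)=C(OC)C=C(COC(=O)CCCCCCCCCCCCCCC)C1Oc2cc(C)cc(OC)c2C(=O)OC
F5 | step 10 | methyl 2-{2-[(hexadecanoyloxy)methyl]-6-hydroxy-4-methoxy-5-(trimethylsilyl)phenoxy}-6-methoxy-4-methylbenzoate | CCCCCCCCCCCCCCCC(=O)OCc1cc(OC)c([Si](C)(C)C)c(O)c1Oc1cc(C)cc(OC)c1C(=O)OC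
F6 | step 8 | methyl 2-{[(E)-2-[(hexadecanoyloxy)methyl]-3-oxobut-1-en-1-yl]oxy}-6-methoxy-4-methylbenzoate | CC(=O)/C(COC(=O)CCCCCCCCCCCCCCC)=C/Oc1cc(C)cc(OC)c1C(=O)OC
F7 | step 8 | methyl 2-{[(E)-6,6,6-trifluoro-2-[(hexadecanoyloxy)methyl]-3,5-dioxohex-1-en-1-yl]oxy}-6-methoxy-4-methylbenzoate | O=C(CC(=O)C(F)(F)F)/C(COC(=O)CCCCCCCCCCCCCCC)=C/Oc1cc(C)cc(OC)c1C(=O)OC
F8 | step 3 | tert-butyl 3-[(tert-butyldimethylsilyl)oxy]-2-oxopropanoate | CC(C)(C)OC(=O)C(=O)CO[Si](C)(C)C(C)(C)C
F9 | step 3 | tert-butyl (Z)-3-bromo-2-{[(tert-butyldimethylsilyl)oxy]methyl}acrylate | CC(C)(C)OC(=O)/C(CO[Si](C)(C)C(C)(C)C)=C\Br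
F0 | step 4 | none | none
A1 | alternative 1 | methyl 2-methoxy-6-{4-methoxy-2-(methoxymethoxy)-6-[(methoxymethoxy)methyl]phenoxy}-4-methylbenzoate | COCOCc1cc(OC)cc(OCOC)c1Oc1cc(C)cc(OC)c1C(=O)OC
A2 | alternative 1 | 2-(ethynyloxy)-5-methoxy-1-(methoxymethoxy)-3-[(methoxymethoxy)methyl]benzene | C#COc1c(COCOC)cc(OC)cc1OCOC
A3 | alternative 1 | methyl 4-methoxy-6-methyl-2-oxo-2H-pyran-3-carboxylate | COC(=O)c1c(OC)cc(C)oc1=O
A4 | alternative 1 | 4-methoxy-2-(methoxymethoxy)-6-[(methoxymethoxy)methyl]phenol | Oc1c(COCOC)cc(OC)cc1OCOC
A5 | alternative 2 | methyl 2-({trans-6-{[(tert-butyldimethylsilyl)oxy]methyl}-2,4-dioxocyclohexyl}oxy)-6-hydroxy-4-methylbenzoate (racemic, one enantiomer drawn) | COC(=O)c1c(O)cc(C)cc1O[C@@H]1[C@@H](CO[Si](C)(C)C(C)(C)C)CC(=O)CC1=O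
A6 | alternative 2 | methyl 2-hydroxy-4-methyl-6-(2-oxopropoxy)benzoate | COC(=O)c1c(O)cc(C)cc1OCC(C)=O
A7 | alternative 2 | methyl (E)-4-[(tert-butyldimethylsilyl)oxy]but-2-enoate | COC(=O)/C=C/CO[Si](C)(C)C(C)(C)C
A8 | alternative 3 | methyl 2-hydroxy-6-{4-methoxy-2-(methoxymethoxy)-6-[(methoxymethoxy)methyl]phenoxy}-4-methylbenzoate | COCOCc1cc(OC)cc(OCOC)c1Oc1cc(C)cc(O)c1C(=O)OC
A9 | alternative 3 | methyl 3-{4-methoxy-2-(methoxymethoxy)-6-[(methoxymethoxy)methyl]phenoxy}prop-2-ynoate | COC(=O)C#COc1c(COCOC)cc(OC)cc1OCOC
A10 | alternative 3 | 1-methoxy-3-methyl-1-(trimethylsilyloxy)buta-1,3-diene (ketene acetal geometry not defined) | COC(O[Si](C)(C)C)=CC(C)=C
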